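**Compound numbering used throughout:** 1–6 are the building blocks and early intermediates, 7 is the open-chain Michael adduct, 8 the cyclohexanedione, 9–13 the enol ether and aromatisation intermediates, 14 the phenol aldehyde, 15 prenyl bromide, 16 the prenylated aldehyde, 17 the target.

## The problem

Compound 17 is a diaryl ether with three ortho substituents around the ether oxygen. Ring A is a methyl salicylate (ester at C1, chelated phenol at C2, methyl at C4, ether oxygen at C6). Ring B is bound through C1 and carries hydroxymethyl at C2, methoxy at C4 and a prenyl ether at C6. The rings are not fused and the target has no stereocentre, so no element of stereocontrol is needed; any sp3 centre made on the way only has to be erased. The difficulty is regiochemical and chemoselective: the ether oxygen lies between an ester on one ring and two substituents on the other, which makes an intermolecular aryl–oxygen coupling slow, and ring B carries three different oxygen substituents that must be told apart. The aryl prenyl ether is the most fragile group (acid, electrophilic oxidants, hydrogenation, thermal Claisen shift to the free C5 position) and has to be introduced late. The benzylic alcohol could lactonise onto the neighbouring ester under forcing conditions, and the ring A phenol must stay free while other hydroxyls are alkylated. The feature that opens the structure is the oxygen pattern of ring B: the oxygens at C4 and C6 are 1,3-related, the aryloxy carbon C1 is next to C6 and the one-carbon branch is on C2. That is the pattern of a 4-aryloxy-5-substituted cyclohexane-1,3-dione, one dehydrogenation below the arene, in which the two oxygens are chemically different and the hindered aryl–oxygen bond becomes an ordinary phenol alkylation.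

## Retrosynthesis

**17 ⇒ 16.** No skeletal bond is cut; the hydroxymethyl group at C2 of ring B is traced to a formyl group. The branch carbon is kept at the aldehyde level because it can then enter as a dimethyl acetal, which is inert to alkoxide and not enolisable. A protected alcohol would need a building block that cannot be bought and a deprotection next to the prenyl ether. Aldehyde 16 already holds everything else of 17. The forward step must reduce an aromatic aldehyde without touching a hindered, hydrogen-bonded methyl ester.

**16 ⇒ 14 + 15.** The O–CH2 bond of the prenyl ether is cut. Introducing the prenyl group earlier is the neighbouring option, but the ether would not survive the oxidative aromatisation or the aqueous acid that come before. Phenol 14 has two free hydroxyls, so the alkylation with 15 must choose the ring B hydroxyl at C6 over the chelated ring A hydroxyl.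

**14 ⇒ 10.** No bond is cut; ring B is taken back by one dehydrogenation to the 6-aryloxy-3-methoxycyclohex-2-enone 10, and the aldehyde to its acetal. In 10 the C4 oxygen is already an enol methyl ether and the C6 oxygen is a ketone, so aromatisation releases exactly one free phenol, at C6. Aromatising to a resorcinol and differentiating its two hydroxyls afterwards offers no comparable handle. The forward sequence (enol silylation to 11, hydride abstraction by a quinone to 12, acidic work-up through 13) must keep the acetal intact until the ring is aromatic. A free aldehyde beta to the aryloxy group on a non-aromatic ring would expel ring A as a phenoxide.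

**10 ⇒ 9 ⇒ 8.** The methyl–oxygen bonds of the ester and of the enol ether are cut, in that order. Enol etherification comes first and under acid, where it is reversible and should place the methoxy group on the carbonyl remote from the aryloxy carbon. The carboxyl is methylated only after the dione is capped, since a free 1,3-dione would be C-methylated under the same conditions. Dione 8 is simpler than 10 by two methyl groups; the forward demand is regioselectivity in the enol ether formation.

**8 ⇒ 5 + 6 (key disconnection).** Bonds C1–C2 and C4–C5 of the future ring B are cut. Forward, this is a conjugate addition of the aryloxy-bearing carbon of ketone 5 to enoate 6, giving the open-chain adduct 7, followed by a Claisen closure of the methyl ketone onto the ester. Cutting C2–C3 and C4–C5 instead (a malonate-type annulation) would need an alpha-aryloxy enone and a later decarboxylation. Cutting the aryl–oxygen bond at the dione stage would need a leaving group on a 1,3-dione. The chosen cut uses the natural acidity of an aryloxyacetone and reduces a ring with two adjacent sp3 centres to an acyclic ketone and a C4 enoate. The forward reaction must add through the aryloxy carbon and not through the methyl group, and ring A must stay out of it, which is why 5 is a free acid that reacts as its carboxylate.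

**5 ⇒ 4 ⇒ 2 + 3, and 2 ⇒ 1.** The O–CH2 bond of the acetonyl ether and the benzyl ester are cut. The hindered diaryl ether bond of 17 is thus made as an alkylation of a phenol with 3. The carboxyl must be masked during this alkylation, since a free carboxylate would be alkylated first. The mask must come off under neutral conditions, because a 2,6-disubstituted benzoate resists saponification and the aryloxy ketone is base-sensitive; a benzyl ester removed by hydrogenolysis meets both needs. The forward demand is mono-alkylation of one of two equivalent phenols in 2.

## Roads not taken

**Alternative 1:** The cut removes two bonds on adjacent carbons of ring A, the diaryl C6–O bond and the C1–carboxyl bond. In the forward step CsF strips the silyl and triflate groups from A2 and creates a strained triple bond between C1 and C6. The phenoxide of A3 adds at C6, and the aryl anion at C1, stabilised by the neighbouring methoxymethoxy group, is trapped by carbon dioxide A4 to give acid A1.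
- Merits: three components are joined in one flask, the congested ether and a C–C bond form together, and the regiochemistry follows from the polarisation of a 3-alkoxy aryne. A1 is an esterification and two deprotections from 17.
- Weak points: A3 is a 2,6-disubstituted phenoxide that is itself carbonated by A4, so its addition competes with fluoride and with self-reaction of the short-lived intermediate. Protonation of the aryl anion would give the ether without the carboxyl. Fluoride threatens the benzylic silyl ether. The methoxymethyl group must finally be removed with acid while the prenyl ether is present. Both A2 and A3 need several steps, and A3 poses the three-oxygen problem on a finished arene.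
- Comparison: this road is more convergent and avoids both the dehydrogenation and the enol ether regiochemistry of the chosen plan. Against that, the chosen plan makes its aryl–oxygen bond by an unhindered alkylation with no competing pathway, differentiates the ring B oxygens through ring construction, removes nothing acid-labile after the prenyl group is in place, and starts from four purchased compounds.

**Alternative 2:** Ring B is assembled by photochemical vinylketene benzannulation. Irradiation of diazoketone A6 causes a Wolff shift (bond C2–C3). The resulting ketene takes up methoxyethyne A7 (bonds C3–C4 and C5–C6), and four-electron ring opening followed by six-electron closure (bond C6–C1) gives phenol A5.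
- Merits: the two ring B oxygens differ by origin, the C6 hydroxyl from the ketene carbonyl and the C4 methoxy group from A7. No selectivity question arises and no oxidation-level adjustment is needed. In this respect the road is better than the chosen plan, and its endgame (prenylation, desilylation) is shorter.
- Weak points: A6 is a beta-aryloxy diazo enone that needs a long and delicate preparation and is sensitive to light and acid. A7 is volatile and unstable. The photochemical step is hard to scale.
- Comparison: the chosen plan offers a short front end from cheap reagents and purely thermal, scalable operations. It accepts in exchange one regioselective enol etherification and one dehydrogenation.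

**Alternative 3:** Ring A is cut at C1–C2 and C5–C6. Forward, the ketene silyl acetal diene A10 adds across the aryloxypropiolate A9 in a Diels–Alder reaction. Loss of the silyl and methoxy groups from the former acetal carbon then gives the salicylate A8, one desilylation from 17.
- Merits: this is the most convergent road. The ring A pattern is fixed by polarity matching (nucleophilic diene terminus to the aryloxy-bearing alkyne carbon), and after the key step it is shorter than any other plan.
- Weak points: A9 is an ynol ether that has to be made from the hindered phenol A3 with strong-base chemistry. Its donor-substituted alkyne is a deactivated dienophile, so heat is needed, and heat invites Claisen rearrangement of the aryl prenyl ether to C5 of ring B. A10 is hydrolytically sensitive. A3 is needed again, with its own multi-step preparation.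
- Comparison: the chosen plan cannot match the convergence or the endgame. It avoids heating a prenyl ether, avoids preparing A3 and A9, and carries the prenyl group only through two mild steps.

Key step: step 4

Remark: 17 is achiral; 7–10 are racemic diastereomer mixtures and 11 is racemic, and no configuration is assigned because every sp3 centre of ring B is removed in step 7. Compound 6 is treated as a purchasable building block.

## Route

Step 1
Reactants: 1 2,6-dihydroxy-4-methylbenzoic acid
Product: 2 benzyl 2,6-dihydroxy-4-methylbenzoate
Conditions: BnBr, KHCO3, DMF, rt
Reagents that add atoms: benzyl bromide, BrCc1ccccc1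
Why: Carboxylate alkylation (SN2) with a weak base: KHCO3 deprotonates only the carboxylic acid, whose anion is benzylated in DMF while the two hydrogen-bonded phenols stay untouched.

Step 2
Reactants: 2 benzyl 2,6-dihydroxy-4-methylbenzoate; 3 chloroacetone
Product: 4 benzyl 2-hydroxy-4-methyl-6-(2-oxopropoxy)benzoate
Conditions: K2CO3 (1.1 equiv), NaI (cat.), acetone, 40 °C
Reagents that add atoms: none
Why: Williamson ether synthesis; after the first alkylation the remaining hydroxyl is held in a strong hydrogen bond to the ester carbonyl, so one equivalent of 3 should stop at the mono-ether, and carbonate in acetone is too weak to close the acetonyl ether onto the ester.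

Step 3
Reactants: 4 benzyl 2-hydroxy-4-methyl-6-(2-oxopropoxy)benzoate
Product: 5 2-hydroxy-4-methyl-6-(2-oxopropoxy)benzoic acid
Conditions: H2 (1 atm), 10% Pd/C, EtOAc, rt
Reagents that add atoms: none
Why: Hydrogenolysis of a benzyl ester under neutral conditions; the aliphatic ketone and the aryl ether are not reduced at 1 atm and room temperature, and no base touches the enolisable aryloxyacetone.

Step 4
Reactants: 5 2-hydroxy-4-methyl-6-(2-oxopropoxy)benzoic acid; 6 methyl (E)-4,4-dimethoxybut-2-enoate
Product: 8 2-{[6-(dimethoxymethyl)-2,4-dioxocyclohexyl]oxy}-6-hydroxy-4-methylbenzoic acid (racemic diastereomer mixture), via open-chain Michael adduct 7 (not isolated)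
Conditions: KOC(CH3)3 (3.3 equiv), THF/DMSO, 0 °C to rt; then cold 1 M HCl to pH 3–4
Reagents that add atoms: none
Why: Two equivalents of KOC(CH3)3 turn 5 into its carboxylate–phenoxide and the third reversibly deprotonates the ketone; the enolate at the aryloxy-bearing carbon, favoured by the inductive effect of the oxygen, adds to the beta carbon of 6 and forms bond C1–C2 (adduct 7). Proton transfer then gives the methyl ketone enolate, which attacks the ester carbonyl in a 6-exo-trig Claisen closure that forms bond C4–C5, expels methoxide and closes the carbocycle that becomes ring B. The sequence is driven by irreversible deprotonation of the 1,3-dione. The closest known reaction is the consecutive Michael–Claisen synthesis of 4-substituted cyclohexane-1,3-diones from substituted acetones and unsaturated esters with the same base. The two new sp3 centres (C1 and C2) form without control, probably trans after equilibration at C1, and both are erased in step 7. The step needs the aryloxy carbon and not the methyl group as Michael donor, which its higher acidity under equilibrating conditions should secure; closure from C1 would give a four-membered ring, so only the methyl side can close. Ring A must stay out of the reaction, and as a carboxylate it cannot be attacked by the adjacent enolate, so Dieckmann closure to a benzofuranone is excluded. The acetal is inert to alkoxide, and the cold, mildly acidic quench should preserve it.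

Step 5
Reactants: 8 2-{[6-(dimethoxymethyl)-2,4-dioxocyclohexyl]oxy}-6-hydroxy-4-methylbenzoic acid
Product: 9 2-{[6-(dimethoxymethyl)-4-methoxy-2-oxocyclohex-3-en-1-yl]oxy}-6-hydroxy-4-methylbenzoic acid
Conditions: MeOH, HC(OMe)3, TsOH·H2O (cat.), rt
Reagents that add atoms: methanol, CO (trimethyl orthoformate, COC(OC)OC, takes up the water and is an equivalent methoxy donor)
Why: Acid-catalysed enol etherification of a cyclic 1,3-dione is reversible, so the more stable isomer should dominate: the carbonyl flanked by two methylene groups (C4) takes the methoxy group, avoiding the allylic strain of a C6 enol ether against the C1 aryloxy group, as known for 4-substituted cyclohexane-1,3-diones. The dry methanolic medium keeps the dimethyl acetal, and the hindered 2,6-disubstituted acid is not esterified under these conditions.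

Step 6
Reactants: 9 2-{[6-(dimethoxymethyl)-4-methoxy-2-oxocyclohex-3-en-1-yl]oxy}-6-hydroxy-4-methylbenzoic acid
Product: 10 methyl 2-{[6-(dimethoxymethyl)-4-methoxy-2-oxocyclohex-3-en-1-yl]oxy}-6-hydroxy-4-methylbenzoate
Conditions: MeI, KHCO3, DMF, rt
Reagents that add atoms: iodomethane, CI
Why: SN2 methylation of the carboxylate with hydrogencarbonate as base; with the dione capped as a vinylogous ester no acidic carbon is left for C-methylation, and the chelated phenol is not deprotonated.

Step 7
Reactants: 10 methyl 2-{[6-(dimethoxymethyl)-4-methoxy-2-oxocyclohex-3-en-1-yl]oxy}-6-hydroxy-4-methylbenzoate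
Product: 14 methyl 2-(2-formyl-6-hydroxy-4-methoxyphenoxy)-6-hydroxy-4-methylbenzoate, via bis-silyl dienol ether 11 (not isolated), via bis-silyl aryl ether acetal 12 (not isolated), via phenol acetal 13 (not isolated)
Conditions: LiN(iPr)2 (2.3 equiv), Me3SiCl, THF, −78 °C; DDQ, 2,6-lutidine, CH2Cl2, 0 °C; then 1 M HCl, THF, rt
Reagents that add atoms: water, O
Why: Enolate formation with Me3SiCl already present traps the enolate (and the ring A phenoxide) as silyl ethers before it can attack the ring A ester, giving the 2-silyloxycyclohexa-1,3-diene 11; either regioisomer of this dienol ether would lead to the same arene. DDQ abstracts an allylic hydride from such dienes and proton loss gives arene 12 (quinone dehydrogenation of a silyl dienol ether). Aqueous HCl then cleaves both aryl silyl ethers (13) and hydrolyses the acetal, which is safe only now that the ring is aromatic and the prenyl group is not yet present.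

Step 8
Reactants: 14 methyl 2-(2-formyl-6-hydroxy-4-methoxyphenoxy)-6-hydroxy-4-methylbenzoate; 15 prenyl bromide
Product: 16 methyl 2-{2-formyl-4-methoxy-6-[(3-methylbut-2-en-1-yl)oxy]phenoxy}-6-hydroxy-4-methylbenzoate
Conditions: K2CO3, DMF, 0 °C to rt
Reagents that add atoms: none
Why: Williamson etherification; the ring B hydroxyl is the only unchelated phenol and should be alkylated first by one equivalent of 15, while the salicylate hydroxyl is held by its hydrogen bond to the ester. DMF favours O- over C-alkylation, and the non-enolisable aldehyde is inert.

Step 9
Reactants: 16 methyl 2-{2-formyl-4-methoxy-6-[(3-methylbut-2-en-1-yl)oxy]phenoxy}-6-hydroxy-4-methylbenzoate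
Product: 17 methyl 2-hydroxy-6-{2-(hydroxymethyl)-4-methoxy-6-[(3-methylbut-2-en-1-yl)oxy]phenoxy}-4-methylbenzoate
Conditions: NaBH4, MeOH/THF, 0 °C
Reagents that add atoms: none
Why: Borohydride reduction of an aromatic aldehyde is fast at 0 °C, while the hindered, chelated methyl ester, the prenyl double bond and the aryl ethers are inert. A short reaction time and neutral work-up should prevent lactonisation of the new benzylic alcohol onto the ester.

## Compound list

1 | 2,6-dihydroxy-4-methylbenzoic acid | Cc1cc(O)c(C(=O)O)c(O)c1 | starting material
2 | benzyl 2,6-dihydroxy-4-methylbenzoate | Cc1cc(O)c(C(=O)OCc2ccccc2)c(O)c1 | intermediate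
3 | chloroacetone (1-chloropropan-2-one) | CC(=O)CCl | starting material
4 | benzyl 2-hydroxy-4-methyl-6-(2-oxopropoxy)benzoate | CC(=O)COc1cc(C)cc(O)c1C(=O)OCc1ccccc1 | intermediate
5 | 2-hydroxy-4-methyl-6-(2-oxopropoxy)benzoic acid | CC(=O)COc1cc(C)cc(O)c1C(=O)O | intermediate
6 | methyl (E)-4,4-dimethoxybut-2-enoate | COC(OC)/C=C/C(=O)OC | starting material
7 | 2-{[4-(dimethoxymethyl)-6-methoxy-2,6-dioxohexan-3-yl]oxy}-6-hydroxy-4-methylbenzoic acid (open-chain Michael adduct, not isolated, racemic diastereomer mixture) | COC(=O)CC(C(OC)OC)C(Oc1cc(C)cc(O)c1C(=O)O)C(C)=O | intermediate
8 | 2-{[6-(dimethoxymethyl)-2,4-dioxocyclohexyl]oxy}-6-hydroxy-4-methylbenzoic acid (racemic diastereomer mixture) | O=C1CC(=O)C(Oc2cc(C)cc(O)c2C(=O)O)C(C(OC)OC)C1 | intermediate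
9 | 2-{[6-(dimethoxymethyl)-4-methoxy-2-oxocyclohex-3-en-1-yl]oxy}-6-hydroxy-4-methylbenzoic acid (racemic diastereomer mixture) | COC1=CC(=O)C(Oc2cc(C)cc(O)c2C(=O)O)C(C(OC)OC)C1 | intermediate
10 | methyl 2-{[6-(dimethoxymethyl)-4-methoxy-2-oxocyclohex-3-en-1-yl]oxy}-6-hydroxy-4-methylbenzoate (racemic diastereomer mixture) | COC(=O)c1c(O)cc(C)cc1OC1C(=O)C=C(OC)CC1C(OC)OC | intermediate
11 | methyl 2-{[6-(dimethoxymethyl)-4-methoxy-2-(trimethylsilyloxy)cyclohexa-1,3-dien-1-yl]oxy}-4-methyl-6-(trimethylsilyloxy)benzoate (not isolated, racemic) | COC(=O)c1c(O[Si](C)(C)C)cc(C)cc1OC1=C(O[Si](C)(C)C)C=C(OC)CC1C(OC)OC | intermediate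
12 | methyl 2-[2-(dimethoxymethyl)-4-methoxy-6-(trimethylsilyloxy)phenoxy]-4-methyl-6-(trimethylsilyloxy)benzoate (not isolated) | COC(=O)c1c(O[Si](C)(C)C)cc(C)cc1Oc1c(O[Si](C)(C)C)cc(OC)cc1C(OC)OC | intermediate
13 | methyl 2-[2-(dimethoxymethyl)-6-hydroxy-4-methoxyphenoxy]-6-hydroxy-4-methylbenzoate (not isolated) | COC(=O)c1c(O)cc(C)cc1Oc1c(O)cc(OC)cc1C(OC)OC | intermediate
14 | methyl 2-(2-formyl-6-hydroxy-4-methoxyphenoxy)-6-hydroxy-4-methylbenzoate | COC(=O)c1c(O)cc(C)cc1Oc1c(O)cc(OC)cc1C=O | intermediate
15 | prenyl bromide (1-bromo-3-methylbut-2-ene) | CC(C)=CCBr | starting material
16 | methyl 2-{2-formyl-4-methoxy-6-[(3-methylbut-2-en-1-yl)oxy]phenoxy}-6-hydroxy-4-methylbenzoate | COC(=O)c1c(O)cc(C)cc1Oc1c(OCC=C(C)C)cc(OC)cc1C=O | intermediate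
17 | methyl 2-hydroxy-6-{2-(hydroxymethyl)-4-methoxy-6-[(3-methylbut-2-en-1-yl)oxy]phenoxy}-4-methylbenzoate | COC(=O)c1c(O)cc(C)cc1Oc1c(CO)cc(OC)cc1OCC=C(C)C | target

## Step count and risk

Total step count: 9. Longest linear sequence: 9 steps (1 to 17); 3, 6 and 15 enter as purchased reagents.

**Step 4 (key step).** The triply charged salt of 5 may be poorly soluble and unreactive. The conjugate addition may also run through the methyl group, which after Claisen closure would give the isomeric 2-aryloxy dione, and 6 may be lost by base-induced deconjugation or oligomerisation. The fallback changes the disconnection and sets out from 5: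
- Condensation of 5 at its activated methylene with 2,2-dimethoxyacetaldehyde (piperidinium acetate, toluene, water removal) would give the alpha-aryloxy enone 2-{[(3Z)-5,5-dimethoxy-2-oxopent-3-en-3-yl]oxy}-6-hydroxy-4-methylbenzoic acid F1.
- A classical malonate annulation (dimethyl malonate, NaOCH3, MeOH, reflux; Michael addition then Claisen closure) would give 2-{[6-(dimethoxymethyl)-5-(methoxycarbonyl)-2,4-dioxocyclohexyl]oxy}-6-hydroxy-4-methylbenzoic acid F2.
- Saponification with aqueous NaOH, acidification to pH 4–5 and gentle warming would decarboxylate F2, and the route is rejoined at 8.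

**Step 5.** Enol ether formation may be poorly regioselective, because the electron-withdrawing aryloxy group makes the C6 carbonyl the more electrophilic one and may offset the steric preference. The fallback sets out from 8 and differentiates the oxygens by geometry instead:
- Exhaustive silylation (Me3SiCl/Et3N, then LiN(iPr)2/Me3SiCl), DDQ and aqueous HCl, as in step 7, would aromatise 8 without differentiation to 2-(2-formyl-4,6-dihydroxyphenoxy)-6-hydroxy-4-methylbenzoic acid F3.
- Lactonisation (DCC, CH2Cl2, high dilution) can only reach the C6 hydroxyl and would give the seven-membered lactone 1,8-dihydroxy-3-methyl-11-oxo-11H-dibenzo[b,e][1,4]dioxepine-6-carbaldehyde F4.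
- Methylation of the only unchelated hydroxyl (MeI, one equivalent, K2CO3, acetone) would give 1-hydroxy-8-methoxy-3-methyl-11-oxo-11H-dibenzo[b,e][1,4]dioxepine-6-carbaldehyde F5.
- Methanolysis of the aryl ester (NaOCH3, MeOH, 0 °C) would open the lactone to the methyl ester and the free C6 phenol. The route is rejoined at 14, and steps 5–7 are replaced.

**Step 7.** Deprotonation at the hindered tertiary C1–H may be slow, the enolate may attack the ring A ester before it is silylated, or the quinone may over-oxidise the electron-rich aryl silyl ether. The fallback sets out from 10 and uses no enolate and no quinone. A palladium-catalysed aerobic dehydrogenation (Pd(OCOCF3)2, 2-(dimethylamino)pyridine, O2 at 1 atm, DMSO, 80 °C, with molecular sieves and without a sulfonic acid additive so that the acetal outlasts the aromatisation) would give 13. Brief treatment with 1 M HCl in THF then rejoins the route at 14. This fallback passes through no compound outside the list (F0).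

**Step 2.** The enolisable aryloxy ketone may condense with itself or cyclise onto the ester under base, and chloroacetone may degrade. Over-alkylation is a lesser risk and is controlled by stoichiometry. The fallback sets out from 2 and masks the ketone as an alkene:
- Alkylation with 3-chloro-2-methylprop-1-ene (K2CO3, DMF) would give benzyl 2-hydroxy-4-methyl-6-[(2-methylprop-2-en-1-yl)oxy]benzoate F6.
- Oxidative cleavage of the 1,1-disubstituted alkene (OsO4 cat., NaIO4, 2,6-lutidine, dioxane/water) would reveal the ketone under non-basic conditions, and the route is rejoined at 4.

## Further compounds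

F1 | step 4 | 2-{[(3Z)-5,5-dimethoxy-2-oxopent-3-en-3-yl]oxy}-6-hydroxy-4-methylbenzoic acid | CC(=O)/C(Oc1cc(C)cc(O)c1C(=O)O)=C/C(OC)OC
F2 | step 4 | 2-{[6-(dimethoxymethyl)-5-(methoxycarbonyl)-2,4-dioxocyclohexyl]oxy}-6-hydroxy-4-methylbenzoic acid (racemic diastereomer mixture) | COC(=O)C1C(=O)CC(=O)C(Oc2cc(C)cc(O)c2C(=O)O)C1C(OC)OC
F3 | step 5 | 2-(2-formyl-4,6-dihydroxyphenoxy)-6-hydroxy-4-methylbenzoic acid | O=Cc1cc(O)cc(O)c1Oc1cc(C)cc(O)c1C(=O)O
F4 | step 5 | 1,8-dihydroxy-3-methyl-11-oxo-11H-dibenzo[b,e][1,4]dioxepine-6-carbaldehyde | O=C1Oc2cc(O)cc(C=O)c2Oc2cc(C)cc(O)c12
F5 | step 5 | 1-hydroxy-8-methoxy-3-methyl-11-oxo-11H-dibenzo[b,e][1,4]dioxepine-6-carbaldehyde | O=C1Oc2cc(OC)cc(C=O)c2Oc2cc(C)cc(O)c12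
F0 | step 7 | none | none
F6 | step 2 | benzyl 2-hydroxy-4-methyl-6-[(2-methylprop-2-en-1-yl)oxy]benzoate | C=C(C)COc1cc(C)cc(O)c1C(=O)OCc1ccccc1
A1 | alternative 1 | 2-(methoxymethoxy)-4-methyl-6-{2-[(tert-butyldimethylsilyloxy)methyl]-4-methoxy-6-[(3-methylbut-2-en-1-yl)oxy]phenoxy}benzoic acid | O=C(O)c1c(OCOC)cc(C)cc1Oc1c(CO[Si](C)(C)C(C)(C)C)cc(OC)cc1OCC=C(C)C
A2 | alternative 1 | 3-(methoxymethoxy)-5-methyl-2-(trimethylsilyl)phenyl trifluoromethanesulfonate | COCOc1cc(C)cc(OS(=O)(=O)C(F)(F)F)c1[Si](C)(C)C
A3 | alternative 1 | 2-[(tert-butyldimethylsilyloxy)methyl]-4-methoxy-6-[(3-methylbut-2-en-1-yl)oxy]phenol | Oc1c(CO[Si](C)(C)C(C)(C)C)cc(OC)cc1OCC=C(C)C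
A4 | alternative 1 | carbon dioxide | O=C=O
A5 | alternative 2 | methyl 2-(tert-butyldimethylsilyloxy)-6-{2-[(tert-butyldimethylsilyloxy)methyl]-6-hydroxy-4-methoxyphenoxy}-4-methylbenzoate | COC(=O)c1c(O[Si](C)(C)C(C)(C)C)cc(C)cc1Oc1c(CO[Si](C)(C)C(C)(C)C)cc(OC)cc1O
A6 | alternative 2 | methyl 2-(tert-butyldimethylsilyloxy)-6-{[(1E)-2-[(tert-butyldimethylsilyloxy)methyl]-4-diazo-3-oxobut-1-en-1-yl]oxy}-4-methylbenzoate | COC(=O)c1c(O[Si](C)(C)C(C)(C)C)cc(C)cc1O/C=C(\CO[Si](C)(C)C(C)(C)C)C(=O)C=[N+]=[N-]
A7 | alternative 2 | methoxyethyne | COC#C
A8 | alternative 3 | methyl 2-{2-[(tert-butyldimethylsilyloxy)methyl]-4-methoxy-6-[(3-methylbut-2-en-1-yl)oxy]phenoxy}-6-hydroxy-4-methylbenzoate | COC(=O)c1c(O)cc(C)cc1Oc1c(CO[Si](C)(C)C(C)(C)C)cc(OC)cc1OCC=C(C)C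
A9 | alternative 3 | methyl 3-{2-[(tert-butyldimethylsilyloxy)methyl]-4-methoxy-6-[(3-methylbut-2-en-1-yl)oxy]phenoxy}prop-2-ynoate | COC(=O)C#COc1c(CO[Si](C)(C)C(C)(C)C)cc(OC)cc1OCC=C(C)C
A10 | alternative 3 | 1-methoxy-3-methyl-1-(trimethylsilyloxy)buta-1,3-diene (E/Z mixture) | COC(O[Si](C)(C)C)=CC(C)=C
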